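If the catalyst kept a pace of its own, whatever the starting material, product per catalyst charged was a clock, and that case was the zero of my scale.

| flask | starting material | partner | free catalyst | temperature | remark | time |
|---|---|---|---|---|---|---|
| gamma | 1 M | 1.5 M (fed, over 40 h) | 28 mM | 55 °C | run made earlier; the fed solution adds 0.10 times the starting volume |  |
| delta | 1 M | 1.5 M (fed, over 40 h) | 44 mM | 75 °C | run made earlier; the fed solution adds 0.10 times the starting volume |  |
| theta | 2 M | 1.5 M (fed, over 40 h) | 20 mM | 55 °C | run made earlier; the fed solution adds 0.10 times the starting volume |  |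
| amber | 1.0 M | 1.50 M | 20 mM | 60 °C | everything together at the start, the whole solution of partner included, so that from the start the volume is larger by 0.10 times the starting volume | 40 h |
| violet | 1.0 M | 1.50 M (fed, over 40 h) | 20 mM | 90 °C | the fed solution adds 0.10 times the starting volume | 40 h |

| run | time / h | product / % | starting material / % |
|---|---|---|---|
| gamma | 30.0 | 1.9 | 99.1 |
| gamma | 60.0 | 4.1 | 95.7 |
| gamma | 96.0 | 7.5 | 93.1 |
| gamma | 120 | 9.2 | 90.3 |
| gamma | 144 | 12.0 | 88.5 |
| gamma | 192 | 14.7 | 82.9 |
| delta | 3.00 | 0.2 | 100.6 |
| delta | 10.0 | 2.1 | 97.0 |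
| delta | 20.0 | 7.9 | 91.1 |
| delta | 30.0 | 17.3 | 82.1 |
| delta | 40.0 | 28.7 | 72.6 |
| delta | 48.0 | 36.4 | 63.9 |
| delta | 60.0 | 48.8 | 51.3 |
| theta | 15.0 | 0 | 99.9 |
| theta | 30.0 | 0.8 | 99.2 |
| theta | 60.0 | 1.3 | 97.9 |
| theta | 96.0 | 2.7 | 97.9 |
| theta | 192 | 5.2 | 94.6 |

(readings scatter by 0.5 percentage points)

- charges are per starting volume, the dose included; the dosed solution carries all of it
- steps that have been proposed: catalyst intermediate D -> free catalyst + product; starting material + catalyst intermediate B -> catalyst intermediate C; partner + free catalyst <-> catalyst intermediate A; catalyst intermediate A -> catalyst intermediate B; catalyst intermediate C -> catalyst intermediate D; catalyst intermediate C -> spent catalyst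

1. the flask that ends with the higher amount of product, in percent of the starting material charged, or "neither" when 2 percentage points or less lies between them (amber / violet / neither)
2. final product, as a percentage of the starting material charged, in amber
3. final product, as a percentage of the starting material charged, in violet

I read the pace two ways at 55 °C, each as a slope after dosing had ended. Between 60.0 h and 192 h, gamma gave 0.0287 h⁻¹. Theta, with twice the starting material and a different catalyst charge, gave 0.0295 h⁻¹. Two different flasks read about the same, so I trusted the number. A third reading parted from its neighbour: delta's mean over dosing, 0.163 h⁻¹, lay below its slope after dosing, 0.228 h⁻¹. The mean was the one that cheated, since partner was still going in, so I kept the ratio 0.714 as the cost of dosing.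

Gamma's and delta's slopes gave an activation energy of 98.5 kJ mol⁻¹. From it came the turnover frequency, the product formed per catalyst charged per hour with the partner present in full: 0.0493 h⁻¹ at 60 °C, and 0.932 h⁻¹ at 90 °C. Multiplying by c(free catalyst) and the time and dividing by c(starting material), I reckoned 3.95% for amber. For violet, with the dosing ratio as well, I reckoned 53.2%.

The forecast said violet, with 4.5% for amber and 42% for violet, on this ground: “So the reaction is zero order in starting material and first order in catalyst.” For violet it stood below my figure.

Amber gave 4.30% and violet 44.2%, so violet made more and the forecast held.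

    catalyst intermediate D → free catalyst + product (k = 0.00966 s⁻¹, Ea = 88.0 kJ mol⁻¹)
    starting material + catalyst intermediate B → catalyst intermediate C (k = 0.0906 L mol⁻¹ s⁻¹, Ea = 76.0 kJ mol⁻¹)
    partner + free catalyst ⇌ catalyst intermediate A (K = 5.06 L mol⁻¹, k = 5.04 × 10⁻⁴ L mol⁻¹ s⁻¹, Ea = 73.0 kJ mol⁻¹, ΔH = 5.00 kJ mol⁻¹)
    catalyst intermediate A → catalyst intermediate B (k = 6.37 × 10⁻⁴ s⁻¹, Ea = 108 kJ mol⁻¹)
    catalyst intermediate C → catalyst intermediate D (k = 0.0159 s⁻¹, Ea = 98.0 kJ mol⁻¹)
    catalyst intermediate C → spent catalyst (k = 1.57 × 10⁻⁵ s⁻¹, Ea = 115 kJ mol⁻¹)
    (constants at 90 °C)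

Amber's own frequency, 0.0537 h⁻¹, stood near the carried 0.0493 h⁻¹. In amber at 40.0 h, 63.1% of the catalyst sat as catalyst intermediate A, a resting state, and its step to catalyst intermediate B had a half-life of 7.6 h. In violet at 40.0 h that share was 36.8%, smaller than amber's, and the half-life of the step alone was 0.30 h, shorter than amber's. Amber left until 4.0 d should, by the carried frequency, hold 9.47%, and it held 10.7%.

(The runs come from a simulation from invented constants, and the scatter is random.)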